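The data are calculated on assumed constants; the scatter is artificial.

Read the red run first, since the new flask repeats its feed of X and its [Q] and carries twice the loading of L.

common to all: X 0.30 M (fed, over 40 s)

| flask | Q | L | remark | time |
|---|---|---|---|---|
| red | 0.30 M | 0.05 mol% | run made earlier |  |
| flask | 0.300 M | 0.1 mol% |  | 6.0 min |

red run (percent of the X charged)

| time / s | D / % | X / % |
|---|---|---|
| 10.0 | 3.0 | 22.2 |
| 12.0 | 1.8 | 26.8 |
| 20.0 | 2.4 | 39.8 |
| 40.0 | 8.5 | 69.6 |

(readings scatter by 1 percentage point)

- the average divides the monomer in chains by the number of chains, living and dead together; two radicals that join make one chain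
- candidate steps: X + E -> D + E; 2 E -> Z; L -> 2 J; Q + X -> G; X + J -> E + D
- the earlier runs do not show the number of chains; that part of a forecast is a guess
- percentages count the whole charge, also what has not yet gone in
- no earlier run changes the charge of L; that part of a forecast is a guess

- average number of monomer units in a chain (living and dead chains, two that joined counted as one) at 6.0 min
- part of the X that has reacted at 6.0 min

At 40.0 s the feed has brought in the whole charge, yet X and D together read 78.1 %, so book the missing 21.9 % as G, and take the area under the rising X curve as a triangle, 13.9 s at full charge. Divide that area by each product to get two readings: a pseudo-first-order clock of 63.6 s for the loss to G and 164 s for growth to D. Stack the rungs: the feed of 40 s is shorter than G's clock, G's clock is shorter than D's, and D's is shorter than the 360 s allowed.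

Add the rung no run shows, as my own guess: if L makes E and E dies in pairs, [E] goes with the square root of L, so D's clock shortens to 116 s and X's joint clock is 41.0 s. If both clocks hold steady to the end, which is my assumption and no reading, the time after the feed spans 7.80 such lives, so expect nearly all of X to react, with 35.4 % of it becoming D.

Now count chains: each L gives two J, each J starts one E, and two E join into one Z, so take the chain count, one finished chain per L charged, as 3.00 × 10⁻⁴ M, guessing that L gets spent. Divide D by it, and my dp is 354, an estimate that keeps the steady clocks although this count takes L as spent.

The forecast says a dp of 1000 and a c of 99 %, with the remark “Partial decomposition gives more; this is a guess.” Its dp is higher than mine.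

The flask gives a dp of 243 and a c of 94.4 %.

    X + E → D + E, rate k1*[E]*[X] (k = 81000 /M/s)
    2 E → Z (k = 4.30 × 10⁸ /M/s)
    L → 2 J (k = 0.0400 /s)
    Q + X → G (k = 0.0540 /M/s)
    X + J → E + D (k = 2.30 × 10⁶ /M/s)

In this flask L is down to 20.2 % of its charge at 0.667 min, and D ends at 24.3 % of the X charged, which is 25.7 % of the X reacted, less than my share. Divide that D by the chain count and get 243. In the neighbour charged with 0.075 M of Q and the same L, the same division of its D, 33.1 %, gives 331, and the dp of that flask stands at 331.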